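**Late times.** Left long enough with working catalyst, both flasks head for one balance, where the two equilibrium constants put 49.9% in the isomer of the product, 29.3% in the starting material and 20.8% in the target.

in all of them: starting material 23 mM; free catalyst 2.5 mol%; added ligand 0.42 mM

| run | time |
|---|---|
| Thursday's | 12 min |
| Saturday's | 40 min |

    starting material + free catalyst ⇌ target + free catalyst, rate k1*[starting material]*[free catalyst] forward; the back reaction follows from the equilibrium constant (K1 = 0.71, k1 = 4.0 M⁻¹ s⁻¹)
    target + free catalyst ⇌ isomer of the product + free catalyst, rate k2*[free catalyst]*[target] forward; the back reaction follows from the equilibrium constant (K2 = 2.4, k2 = 3.8 M⁻¹ s⁻¹)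
    isomer of the product + free catalyst ⇌ starting material + free catalyst, rate k3*[free catalyst]*[isomer of the product] forward; the back reaction follows from the equilibrium constant (k3 = 4.9 M⁻¹ s⁻¹)
    free catalyst + added ligand ⇌ idle complex, settled at all times (K4 = 46000 M⁻¹)
    free catalyst + target → spent catalyst (k5 = 1.1 M⁻¹ s⁻¹)

- which of these there is most of at the end, counted by the starting material in it, Thursday's (isomer of the product / starting material / target)
- which of these there is most of at the end, counted by the starting material in it, Saturday's (isomer of the product / starting material / target)
- how much there is at the end of the one of these that leads, in percent of the starting material charged: Thursday's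
- how much there is at the end of the one of these that leads, in percent of the starting material charged: Saturday's

**Free catalyst.** Each turning is pseudo-first-order in its substrate while free catalyst holds, so free catalyst is our clock. We charge 0.575 mM of catalyst against 0.42 mM of ligand. As a first answer, let the ligand bind whole, which leaves 0.155 mM. But at that level some ligand stays unbound, and each unbound ligand frees one catalyst. Putting this back gives 0.214 mM, then 0.192 mM, then 0.198 mM, and there the rounds have closed in.

**Opening dose.** Starting material leaves by two ways, to target and to isomer, with constants summing to 12.3 M⁻¹ s⁻¹. We define the opening dose as that sum times the free catalyst at balance times the time: the number of e-foldings the opening clock allows. Thursday's dose is 1.76 and Saturday's 5.88. Both are ceilings, since target also consumes catalyst. With target at its balance share, a free catalyst lasts about 3.17 min, shorter than Thursday's 12 min. So we commit to the isomer leading on Saturday's and leave Thursday's open.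

**The forecast.** It names starting material for Thursday's at 45.3% and isomer of the product for Saturday's at 42.8%, on the ground that “Target kills catalyst, and ligand then mops up the remainder”.

**The flasks.** Thursday's ends with starting material leading at 45.4%, Saturday's with isomer of the product at 43.3%.

**What dose buys.** Saturday's dose is 3.33 times Thursday's, and that difference in time is the main reason for the gap in isomer between the two flasks, Saturday's 43.3% against Thursday's 37.4%, a gain of 5.9 percentage points. A further flask like Saturday's, with 14 mM of starting material, carries 0.350 mM of catalyst, less than the ligand. The same balance leaves 0.0527 mM free, a dose of 1.56 against Thursday's 1.76. It ends with 46% starting material, 37.2% isomer and 16.2% target, against Thursday's 45.4%, 37.4% and 16.3%.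

The numbers of this flask are assumed; the run is a simulation.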